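**Retrosynthetic overview**
- The (3S) target comes from its tris-MOM ether, and that from an isoflavone: the C3–OH and the C3 stereocentre are set in one flask by 1,4-hydride addition and enolate hydroxylation with an enantiopure N-sulfonyloxaziridine (reductase-then-hydroxylase logic).
- The prenyl C–C bond comes from an aryl bromide (Stille), placed after the oxidative step that an alkene would not survive.
- Ring C is the only ring made (rings A and B are bought). It comes from a 2'-hydroxychalcone by an oxidative 1,2-aryl shift (the counterpart of isoflavone synthase), followed in the same flask by oxa-Michael closure of the ring A phenol (the counterpart of chalcone isomerase).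
- The chalcone comes from a Claisen–Schmidt condensation of MOM-protected resacetophenone with 5-bromo-4-methoxy-2,3-bis(methoxymethoxy)benzaldehyde.

Assumption: the facial sense of the oxaziridine in step 7 is taken by analogy with the Z-enolate of deoxybenzoin and is not verified for this enolate; if the 3R alcohol forms, the antipodal oxaziridine (equally available) is used with no other change.

**Step 1**
Reactants: 1 2,4-dihydroxyacetophenone
Product: 2 ketone 1-[2-hydroxy-4-(methoxymethoxy)phenyl]ethan-1-one
Conditions: MOMCl (1.1 equiv), K2CO3, acetone, 0 °C to rt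
Reagents that add atoms: chloromethyl methyl ether (MOMCl), COCCl
Why: The 2-OH is tied up in a hydrogen bond to the ketone, so the free and more acidic 4-OH is alkylated selectively (Williamson O-alkylation, MOM protection).

**Step 2**
Reactants: 3 2,3-dihydroxy-4-methoxybenzaldehyde
Product: 4 aldehyde 5-bromo-2,3-dihydroxy-4-methoxybenzaldehyde
Conditions: Br2 (1.0 equiv), NaOAc, AcOH, 0 °C to rt
Reagents that add atoms: bromine, BrBr
Why: Electrophilic aromatic bromination goes to C5, which is para to the 2-OH, ortho to the 4-OMe and meta to the formyl group, whereas C6 is ortho to the formyl group (same preference as the 5-bromination of o-vanillin).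

**Step 3**
Reactants: 4 5-bromo-2,3-dihydroxy-4-methoxybenzaldehyde
Product: 5 aldehyde 5-bromo-4-methoxy-2,3-bis(methoxymethoxy)benzaldehyde
Conditions: NaH (2.4 equiv), DMF, 0 °C; MOMCl (2.4 equiv), 0 °C to rt
Reagents that add atoms: chloromethyl methyl ether (MOMCl), COCCl
Why: Williamson O-alkylation of both phenoxides (MOM protection) masks the catechol against the base, oxidant, palladium and hydride steps ahead and leaves under mild acid.

**Step 4**
Reactants: 2 1-[2-hydroxy-4-(methoxymethoxy)phenyl]ethan-1-one; 5 5-bromo-4-methoxy-2,3-bis(methoxymethoxy)benzaldehyde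
Product: 6 chalcone (E)-3-[5-bromo-4-methoxy-2,3-bis(methoxymethoxy)phenyl]-1-[2-hydroxy-4-(methoxymethoxy)phenyl]prop-2-en-1-one
Conditions: KOH, EtOH/H2O, rt, 48 h
Reagents that add atoms: none
Why: Claisen–Schmidt (crossed aldol) condensation of a methyl ketone with a non-enolisable aldehyde gives the E-enone, and the chelated 2'-OH stays free for the later ring closure.

**Step 5**
Reactants: 6 (E)-3-[5-bromo-4-methoxy-2,3-bis(methoxymethoxy)phenyl]-1-[2-hydroxy-4-(methoxymethoxy)phenyl]prop-2-en-1-one
Product: 8 bromo-isoflavone 3-[5-bromo-4-methoxy-2,3-bis(methoxymethoxy)phenyl]-7-(methoxymethoxy)-4H-chromen-4-one, via keto acetal 7 (not isolated)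
Conditions: Tl(NO3)3·3H2O (1.2 equiv), MeOH/HC(OMe)3, rt; then NaOMe (6 equiv), MeOH, 50 °C
Reagents that add atoms: none
Why: Oxidative rearrangement of a 2'-hydroxychalcone by trivalent thallium (oxythallation of the enone, methanol capture at the benzylic carbon, 1,2-shift of the electron-rich 4-methoxyaryl ring from Cβ to Cα with loss of monovalent thallium) gives acetal 7, and methoxide then causes E1cB loss of methanol and oxa-Michael addition–elimination of the ring A phenoxide, which closes ring C under conditions that leave the MOM ethers alone.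

**Step 6**
Reactants: 8 3-[5-bromo-4-methoxy-2,3-bis(methoxymethoxy)phenyl]-7-(methoxymethoxy)-4H-chromen-4-one
Product: 9 prenyl-isoflavone 3-[4-methoxy-2,3-bis(methoxymethoxy)-5-(3-methylbut-2-en-1-yl)phenyl]-7-(methoxymethoxy)-4H-chromen-4-one
Conditions: tributyl(3-methylbut-2-en-1-yl)stannane (1.5 equiv), Pd(PPh3)4 (5 mol %), DMF, 100 °C
Reagents that add atoms: tributyl(3-methylbut-2-en-1-yl)stannane, CCCC[Sn](CCCC)(CCCC)CC=C(C)C
Why: Stille cross-coupling, in which zerovalent palladium inserts into the Ar–Br bond and the allyl-palladium intermediate reductively eliminates at its unhindered CH2 terminus, gives the linear prenyl arene under neutral conditions that spare the MOM ethers.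

**Step 7**
Reactants: 9 3-[4-methoxy-2,3-bis(methoxymethoxy)-5-(3-methylbut-2-en-1-yl)phenyl]-7-(methoxymethoxy)-4H-chromen-4-one
Product: 11 alcohol (3S)-3-hydroxy-3-[4-methoxy-2,3-bis(methoxymethoxy)-5-(3-methylbut-2-en-1-yl)phenyl]-7-(methoxymethoxy)-2,3-dihydro-4H-chromen-4-one, via potassium enolate 10 (not isolated)
Conditions: K[HB(s-Bu)3] (1.1 equiv), THF, −78 °C; then (−)-[(8,8-dichlorocamphoryl)sulfonyl]oxaziridine (1.5 equiv), −78 to −40 °C; AcOH quench
Reagents that add atoms: (−)-[(8,8-dichlorocamphoryl)sulfonyl]oxaziridine (from (1R)-(−)-10-camphorsulfonic acid), CC1(C)[C@H]2CC[C@@]13CS(=O)(=O)N4O[C@]34C2(Cl)Cl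
Why: Proposed new method: conjugate hydride addition to C2 of the isoflavone (the known trialkylborohydride reduction of isoflavones to isoflavanones) gives the tetrasubstituted potassium enolate 10 regiospecifically, and the enantiopure N-sulfonyloxaziridine then transfers its oxygen to one enolate face by SN2-type attack at O (Davis asymmetric enolate hydroxylation, closest precedents the enolates of 3-substituted chroman-4-ones and 2-substituted 1-tetralones), so the quaternary C3 centre is set as S by reagent control and cannot epimerise afterwards.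

**Step 8**
Reactants: 11 (3S)-3-hydroxy-3-[4-methoxy-2,3-bis(methoxymethoxy)-5-(3-methylbut-2-en-1-yl)phenyl]-7-(methoxymethoxy)-2,3-dihydro-4H-chromen-4-one
Product: 12 target (3S)-3-[2,3-dihydroxy-4-methoxy-5-(3-methylbut-2-en-1-yl)phenyl]-3,7-dihydroxy-2,3-dihydro-4H-chromen-4-one
Conditions: 3 M HCl, MeOH/THF, 45 °C
Reagents that add atoms: none
Why: Acid-catalysed acetal exchange with methanol removes the three MOM groups; the tertiary α-ketol resists ionisation (cation next to C=O), the prenyl group has no ortho-OH to cyclise onto, and no bond to C3 is broken, so the S configuration is kept.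

**Compound list**
1 | 2,4-dihydroxyacetophenone | CC(=O)c1ccc(O)cc1O | starting material
2 | 1-[2-hydroxy-4-(methoxymethoxy)phenyl]ethan-1-one | COCOc1ccc(C(C)=O)c(O)c1 | intermediate
3 | 2,3-dihydroxy-4-methoxybenzaldehyde | COc1ccc(C=O)c(O)c1O | starting material
4 | 5-bromo-2,3-dihydroxy-4-methoxybenzaldehyde | COc1c(Br)cc(C=O)c(O)c1O | intermediate
5 | 5-bromo-4-methoxy-2,3-bis(methoxymethoxy)benzaldehyde | COCOc1c(C=O)cc(Br)c(OC)c1OCOC | intermediate
6 | (E)-3-[5-bromo-4-methoxy-2,3-bis(methoxymethoxy)phenyl]-1-[2-hydroxy-4-(methoxymethoxy)phenyl]prop-2-en-1-one | COCOc1ccc(C(=O)/C=C/c2cc(Br)c(OC)c(OCOC)c2OCOC)c(O)c1 | intermediate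
7 | 2-[5-bromo-4-methoxy-2,3-bis(methoxymethoxy)phenyl]-1-[2-hydroxy-4-(methoxymethoxy)phenyl]-3,3-dimethoxypropan-1-one (racemic, not isolated) | COCOc1ccc(C(=O)C(C(OC)OC)c2cc(Br)c(OC)c(OCOC)c2OCOC)c(O)c1 | intermediate
8 | 3-[5-bromo-4-methoxy-2,3-bis(methoxymethoxy)phenyl]-7-(methoxymethoxy)-4H-chromen-4-one | O=c1c(-c2cc(Br)c(OC)c(OCOC)c2OCOC)coc2cc(OCOC)ccc12 | intermediate
9 | 3-[4-methoxy-2,3-bis(methoxymethoxy)-5-(3-methylbut-2-en-1-yl)phenyl]-7-(methoxymethoxy)-4H-chromen-4-one | O=c1c(-c2cc(CC=C(C)C)c(OC)c(OCOC)c2OCOC)coc2cc(OCOC)ccc12 | intermediate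
10 | potassium 3-[4-methoxy-2,3-bis(methoxymethoxy)-5-(3-methylbut-2-en-1-yl)phenyl]-7-(methoxymethoxy)-2H-chromen-4-olate (not isolated) | [K+].[O-]C1=C(c2cc(CC=C(C)C)c(OC)c(OCOC)c2OCOC)COc2cc(OCOC)ccc21 | intermediate
11 | (3S)-3-hydroxy-3-[4-methoxy-2,3-bis(methoxymethoxy)-5-(3-methylbut-2-en-1-yl)phenyl]-7-(methoxymethoxy)-2,3-dihydro-4H-chromen-4-one | COc1c(CC=C(C)C)cc([C@]2(O)COc3cc(OCOC)ccc3C2=O)c(OCOC)c1OCOC | intermediate
12 | (3S)-3-[2,3-dihydroxy-4-methoxy-5-(3-methylbut-2-en-1-yl)phenyl]-3,7-dihydroxy-2,3-dihydro-4H-chromen-4-one | COc1c(CC=C(C)C)cc([C@]2(O)COc3cc(O)ccc3C2=O)c(O)c1O | target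

**Totals**
Total step count: 8. Longest linear sequence: 7 steps (3 → 4 → 5 → 6 → 8 → 9 → 11 → 12).

**Steps most likely to fail**

Step 5 (aryl shift and ring closure in one flask). The MOM ethers must survive the nitric acid released, and the base-mediated closure must outrun methoxide attack on the chromone. The fallback sets out from chalcone 6 and returns at isoflavone 8. The thallium oxidation is taken to acetal 7 as before, but ring C is closed by the classical acid route (10% HCl, MeOH, 60 °C). This knowingly strips all three MOM groups and gives 3-(5-bromo-2,3-dihydroxy-4-methoxyphenyl)-7-hydroxy-4H-chromen-4-one F1. The three phenols are then re-protected (MOMCl, NaH, DMF) to rejoin the route at 8. One extra step is traded for a closure that does not rely on base-induced elimination.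

Step 7 (one-flask reduction and asymmetric hydroxylation). The ee and even the sense of induction on this hindered, ortho-substituted aryl enolate are unproven, and the borane by-product or ring opening of the enolate may interfere. The fallback sets out from 9 and returns at 11. Reduction with Li[HB(s-Bu)3] and a proton quench gives the racemic isoflavanone 3-[4-methoxy-2,3-bis(methoxymethoxy)-5-(3-methylbut-2-en-1-yl)phenyl]-7-(methoxymethoxy)-2,3-dihydro-4H-chromen-4-one F2. Its enolate is then hydroxylated catalytically with O2 under a chiral cinchona-derived quaternary ammonium phase-transfer catalyst (toluene/50% aqueous KOH, P(OEt)3 to reduce the hydroperoxide, 0 °C). The cinchonine- or cinchonidine-derived salt that delivers the 3S alcohol 11 is chosen. The centre is then set by a catalyst-bound ion pair instead of a stoichiometric chiral oxidant.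

Step 8 (global MOM removal). Acid could dehydrate the tertiary α-ketol to the isoflavone or add to the prenyl alkene. The fallback sets out from 9 and returns at 12. The MOM ethers are removed at the acid-robust isoflavone stage (3 M HCl, MeOH, 50 °C) to give 3-[2,3-dihydroxy-4-methoxy-5-(3-methylbut-2-en-1-yl)phenyl]-7-hydroxy-4H-chromen-4-one F3. Silylation (TBSCl, imidazole, DMF) gives the tris-TBS isoflavone F4. The same reduction and oxaziridine hydroxylation as in step 7 then proceeds through the tris-TBS potassium enolate F5 to the tris-TBS (3S)-3-hydroxyisoflavanone F6. Finally Bu4NF/AcOH in THF at 0 °C unmasks the phenols, so the last step is fluoride-mediated and not acidic.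

**Further compounds**
F1 | step 5 | 3-(5-bromo-2,3-dihydroxy-4-methoxyphenyl)-7-hydroxy-4H-chromen-4-one | O=c1c(-c2cc(Br)c(OC)c(O)c2O)coc2cc(O)ccc12
F2 | step 7 | 3-[4-methoxy-2,3-bis(methoxymethoxy)-5-(3-methylbut-2-en-1-yl)phenyl]-7-(methoxymethoxy)-2,3-dihydro-4H-chromen-4-one (racemic) | O=C1c2ccc(OCOC)cc2OCC1c1cc(CC=C(C)C)c(OC)c(OCOC)c1OCOC
F3 | step 8 | 3-[2,3-dihydroxy-4-methoxy-5-(3-methylbut-2-en-1-yl)phenyl]-7-hydroxy-4H-chromen-4-one | O=c1c(-c2cc(CC=C(C)C)c(OC)c(O)c2O)coc2cc(O)ccc12
F4 | step 8 | 7-(tert-butyldimethylsilyloxy)-3-[2,3-bis(tert-butyldimethylsilyloxy)-4-methoxy-5-(3-methylbut-2-en-1-yl)phenyl]-4H-chromen-4-one | O=c1c(-c2cc(CC=C(C)C)c(OC)c(O[Si](C)(C)C(C)(C)C)c2O[Si](C)(C)C(C)(C)C)coc2cc(O[Si](C)(C)C(C)(C)C)ccc12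
F5 | step 8 | potassium 7-(tert-butyldimethylsilyloxy)-3-[2,3-bis(tert-butyldimethylsilyloxy)-4-methoxy-5-(3-methylbut-2-en-1-yl)phenyl]-2H-chromen-4-olate (not isolated) | [K+].[O-]C1=C(c2cc(CC=C(C)C)c(OC)c(O[Si](C)(C)C(C)(C)C)c2O[Si](C)(C)C(C)(C)C)COc2cc(O[Si](C)(C)C(C)(C)C)ccc21
F6 | step 8 | (3S)-7-(tert-butyldimethylsilyloxy)-3-[2,3-bis(tert-butyldimethylsilyloxy)-4-methoxy-5-(3-methylbut-2-en-1-yl)phenyl]-3-hydroxy-2,3-dihydro-4H-chromen-4-one | COc1c(CC=C(C)C)cc([C@]2(O)COc3cc(O[Si](C)(C)C(C)(C)C)ccc3C2=O)c(O[Si](C)(C)C(C)(C)C)c1O[Si](C)(C)C(C)(C)C
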